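Compare how much ligand a molecule of complex with one exchanged meets with how long it stands in the flask. Write Ma for that complex, Mb for the complex with two exchanged, X for the incoming ligand.

all flasks: time 12 h
- alder: starting complex 0.20 M (fed, over 8.0 h); incoming ligand 0.260 M; all else is in the flask from the start; the feed brings no volume worth counting
- ash: starting complex 0.20 M (in portions, 5, over 8.0 h); incoming ligand 0.260 M; first portion at the start, last at 8.0 h
- cedar: starting complex 0.20 M; incoming ligand 0.260 M (fed, over 8.0 h); all else is in the flask from the start; the feed brings no volume worth counting
- larch: starting complex 0.20 M; incoming ligand 0.260 M; everything together at the start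

- the flask with the highest share of complex with one exchanged in complex with one exchanged plus complex with two exchanged ("all alike" if they lie within 1.5 percentage points) (alder / ash / cedar / larch / all alike)
- share of complex with one exchanged in complex with one exchanged plus complex with two exchanged at the end, alder
- share of complex with one exchanged in complex with one exchanged plus complex with two exchanged at the end, ash
- share of complex with one exchanged in complex with one exchanged plus complex with two exchanged at the end, cedar
- share of complex with one exchanged in complex with one exchanged plus complex with two exchanged at the end, larch

    complex with two exchanged + incoming ligand ⇌ leaving ligand + complex with three exchanged (K1 = 0.854, k1 = 0.0281 /M/h)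
    complex with one exchanged ⇌ isomer of the product (K2 = 5.88, k2 = 0.366 /h)
    complex with one exchanged + incoming ligand ⇌ leaving ligand + complex with two exchanged (K3 = 1.4, k3 = 0.162 /M/h)
    complex with one exchanged → over-reaction product (k4 = 0.380 /h)
    incoming ligand → decomposed reagent (k5 = 0.285 /h)
    starting complex + incoming ligand ⇌ leaving ligand + complex with one exchanged (K6 = 2.1, k6 = 0.504 /M/h)
    complex with three exchanged + incoming ligand ⇌ leaving ligand + complex with four exchanged (K7 = 0.546, k7 = 0.210 /M/h)

Mb forms from Ma and X with 0.162 /M/h, and X is lost by decomposition and by the first exchange. Taking starting complex at its charge, that loss is pseudo-first-order at 0.386 /h. In cedar, solve the feed against this loss: X ends near 0.0172 M, and what was fed but is no longer there has been lost at that rate. Fold this into one number, Ξ = k3∫X dt, which is 0.102 for cedar: the ligand exposure, or second exchanges per Ma standing through the run.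

Go to logarithms: the common logarithm of Ξ is −0.991, so Mb should stand about a power of ten below Ma, and the share is the reciprocal of one plus Ξ, or 90.7 % for cedar. Larch gives Ξ = 0.108 and 90.2 %.

Now test it, since Ξ assumes Ma still stands at its mean level at the end. In larch, X has a half-life of 2.4 h by decomposition, shorter than the run, and by this reckoning ends near 0.00254 M. In larch, Ma has a half-life of 1.8 h by its step to over-reaction product, while Mb has 95 h by the forward step to the complex with three exchanged, with X at its charge. So Ma should ebb in larch while Mb stays, and one number is not enough. Commit to cedar, with more late ligand, as highest and near its figure, larch lowest and well under its figure, alder and ash between.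

The forecast gave cedar, with 80 % for alder, 77 % for ash, 85 % for cedar and 65 % for larch, holding that “the second exchange, which needs both the one-exchanged complex and free ligand at once, stays small”.

The simulation gives cedar as highest, with 84.4 % for alder, 80.5 % for ash, 87.0 % for cedar and 67.6 % for larch.

My cedar figure stands 3.7 percentage points above the flask, my larch figure 23 points above. Read cedar's result as Mb per Ma of 0.149, which is 1.47 times Ξ. Take the neighbour of cedar charged with 0.16 M of X. Every loss in the reckoning is first order in X, so Ξ scales with the charge to 0.0627. With the same reading, the share comes to 91.6 %. That neighbour of cedar gives 91.8 %.

(The numbers of this flask are those of an exercise; the result is computed.)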